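All runs stem from a simulated flask for substances that don't exist.

common to all: solid substrate 0.13 M; gas 21 mM (held)
- oak: free catalyst 0.9 mol%; run made earlier
- elm: free catalyst 3.1 mol%; run made earlier
- Tuesday's: free catalyst 2 mol%; time 10 d
- Saturday's: free catalyst 0.6 mol%; time 40 d

| run | time / d | product / % | solid substrate / % |
|---|---|---|---|
| oak | 0.417 | 0.3 | 89.3 |
| oak | 1.25 | 1.8 | 76.1 |
| oak | 2.50 | 4.9 | 65.3 |
| oak | 4.00 | 9.6 | 57.9 |
| oak | 5.00 | 13.9 | 53.8 |
| elm | 0.417 | 0 | 89.2 |
| elm | 1.25 | 3.7 | 75.6 |
| elm | 2.50 | 11.2 | 60.3 |
| elm | 4.00 | 23.0 | 47.2 |
| elm | 5.00 | 30.9 | 40.5 |

(each reading ± 0.5 percentage points)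

- given per volume of solution although it is solid: solid substrate
- at the start none of partner is dissolved
- on the list of suspects stand: starting material + free catalyst <-> catalyst intermediate A; partner + catalyst intermediate A -> catalyst intermediate B; catalyst intermediate B -> by-product + catalyst intermediate C; catalyst intermediate C <-> free catalyst + product; partner -> decomposed reagent; solid substrate <-> starting material; gas <-> partner
- at the start none of the solid substrate is in solution
- what has only dissolved of solid substrate counts as not reacted

1. which of the two ends with the higher amount of product, in percent of the solid substrate charged ("neither" if they lie within 2 percentage points) (Tuesday's / Saturday's / neither)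
2. product at the end, in percent of the solid substrate charged, Tuesday's
3. product at the end, in percent of the solid substrate charged, Saturday's

Not yet product at 5.00 d: 86.1 % of the charge in the oak run, 69.1 % in the elm run. Product made per catalyst charged per day, counted from the start, is the mean turnover frequency: 3.09 /d in the oak run, 1.99 /d in the elm run, so the oak run turns over faster than the elm run.

My own bracket assumes that this frequency keeps falling as the loading rises and does not change with time, which is its weak point. Tuesday's loading lies between the two runs, so its product lies between 39.9 % and 61.8 %. Saturday's loading lies below the oak run's, so the oak frequency gives a floor of 74.1 %, and the charge gives a ceiling of 100 %. A power law through both readings, with exponent 0.354, tightens these to 46.6 % for Tuesday's and 85.6 % for Saturday's.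

The forecast calls the rates “clearly sublinear in catalyst”. It gives 58 % (49 % to 67 %) for Tuesday's and 95 % (80 % to 100 %) for Saturday's, with Saturday's ahead. Both central values stand inside my brackets, but above my tightened figures.

Saturday's ends ahead, with 82.5 % against 52.3 % for Tuesday's.

    starting material + free catalyst ⇌ catalyst intermediate A (K = 4.80 /M, k = 0.00540 /M/s)
    partner + catalyst intermediate A → catalyst intermediate B (k = 0.0340 /M/s)
    catalyst intermediate B → by-product + catalyst intermediate C (k = 0.0690 /s)
    catalyst intermediate C ⇌ free catalyst + product (K = 0.190 M, k = 1.80 × 10⁻⁴ /s)
    partner → decomposed reagent (k = 4.30 × 10⁻⁷ /s)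
    solid substrate ⇌ starting material, rate k6*(cs6 - [starting material]) while solid is left; crystals form when [starting material] > cs6 (solubility = 49.0 mM, k = 9.00 × 10⁻⁶ /s)
    gas ⇌ partner, rate k7*(csat - [partner]) (kL = 1.00 × 10⁻⁵ /s)

At 40.0 d, Saturday's flask holds 0 % solid substrate and 17.2 % of the charge as dissolved starting material. Its mean turnover frequency comes to 3.44 /d, higher than the oak run's 3.09 /d, while Tuesday's gives 2.61 /d, between the elm and oak values. A neighbouring flask, like Saturday's but with 0.22 M of solid substrate, gives 75.1 % at the same loading and time, a mean turnover frequency of 3.13 /d.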